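**Retrosynthetic overview**
1. Target 25 ⇐ global desilylation of 24 ⇐ Z-selective Horner–Wadsworth–Emmons olefination of the C3 phosphonoacetate 21 with aldehyde 23 ⇐ 3β-alcohol 19 ⇐ Luche reduction of enone 18.
2. Ring A (C1–C2–C3–C4–C5–C10) is closed last, at C2–C1, by an intramolecular silyl-triflate aldol of the monocyclic keto-aldehyde 16. The enabling feature is that the ring A oxygens on C1 and C3 sit 1,3 across C2 (aldol retron), C1 hangs on the quaternary C10 (the aldehyde cannot enolise), and C4 carries the exocyclic C15 methylene (the C3 ketone can enolise only toward C2).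
3. 16 ⇐ ring B acid 11: the C10 quaternary centre comes from conjugate vinylation anti to the C5 arm (vinyl = latent C1 aldehyde); the C5 arm (C4, C3) comes from an Ireland–Claisen transfer of chirality from the C9 oxygen; C2 comes from MeLi and C15 from formaldehyde.
4. Ring B is the ring of (R)-carvone and is never formed. C7, α to the temporary C8 ketone, steers C5 and C10 in its carvone configuration and is then epimerised; C8 is reduced under thermodynamic control.
5. Order of rings: ring B (purchased) → ring A (step 11).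

Key step: step 11

Numbering: C1–C15 are eudesmane numbers (C10 angular carbon, C14 its methyl, C15 the exocyclic methylene) and are used for the monocyclic intermediates as well. Bicyclic compounds are named as eudesmanes (trans-fused, 5α-H, 10β-methyl, 7β-isopropyl).
Assumption: (diphenoxyphosphoryl)acetic acid (20) is taken as a purchasable reagent for Z-selective olefination.

Step 1
Reactants: 1 (R)-(−)-carvone
Product: 2 (5R)-2-methyl-5-(propan-2-yl)cyclohex-2-en-1-one
Conditions: H2 (1 atm), RhCl(PPh3)3 (cat.), benzene, 23 °C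
Reagents that add atoms: none
Why: Homogeneous catalytic hydrogenation with RhCl(PPh3)3 should reduce the unhindered 1,1-disubstituted isopropenyl alkene much faster than the trisubstituted conjugated ring alkene, leaving the stereocentre untouched.

Step 2
Reactants: 2 (5R)-2-methyl-5-(propan-2-yl)cyclohex-2-en-1-one
Product: 3 (1R,5R)-2-methyl-5-(propan-2-yl)cyclohex-2-en-1-ol (hydroxyl cis to isopropyl)
Conditions: NaBH4, CeCl3·7H2O, MeOH, −78 → 0 °C
Reagents that add atoms: none
Why: Luche 1,2-reduction, in which axial hydride delivery to the half-chair enone with isopropyl equatorial should give the cis allylic alcohol.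

Step 3
Reactants: 3 (1R,5R)-2-methyl-5-(propan-2-yl)cyclohex-2-en-1-ol
Product: 4 (1S,5R)-2-methyl-5-(propan-2-yl)cyclohex-2-en-1-yl acetate (acetoxy trans to isopropyl)
Conditions: AcOH, PPh3, DIAD, THF, 0 → 23 °C
Reagents that add atoms: acetic acid, CC(=O)O
Why: Mitsunobu esterification, in which acetate displaces the oxyphosphonium group by SN2 with inversion at the carbinol carbon, should give the trans acetate needed for the rearrangement.

Step 4
Reactants: 4 (1S,5R)-2-methyl-5-(propan-2-yl)cyclohex-2-en-1-yl acetate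
Product: 7 2-[(1S,5S)-2-methyl-5-(propan-2-yl)cyclohex-2-en-1-yl]acetic acid (acetic acid arm trans to isopropyl), via silyl ketene acetal 5 (not isolated), via trimethylsilyl ester 6 (not isolated)
Conditions: LiN(i-Pr)2, THF, −78 °C; TMSCl; −78 → 60 °C; then 1 M HCl
Reagents that add atoms: none
Why: Ireland–Claisen rearrangement, which is suprafacial and runs through the conformer with the C–O bond pseudoaxial and isopropyl equatorial, should form the new C5–C4 bond on the face the oxygen leaves and so transfer the C9 configuration to C5.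

Step 5
Reactants: 7 2-[(1S,5S)-2-methyl-5-(propan-2-yl)cyclohex-2-en-1-yl]acetic acid
Product: 8 2-[(1S,5S)-2-methyl-4-oxo-5-(propan-2-yl)cyclohex-2-en-1-yl]acetic acid
Conditions: Rh2(cap)4 (dirhodium tetrakis(caprolactamate), cat.), t-BuOOH (70% in water), 1,2-dichloroethane, 40 °C
Reagents that add atoms: tert-butyl hydroperoxide, CC(C)(C)OO
Why: Dirhodium-catalysed allylic oxidation with t-BuOOH should attack the ring CH2 (C8) next to the CH end of the trisubstituted alkene and give the conjugated enone, and the non-basic medium should leave the C5 and C7 stereocentres unchanged.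

Step 6
Reactants: 8 2-[(1S,5S)-2-methyl-4-oxo-5-(propan-2-yl)cyclohex-2-en-1-yl]acetic acid
Product: 11 2-[(1S,2S,5R)-2-ethenyl-2-methyl-4-oxo-5-(propan-2-yl)cyclohexyl]acetic acid, via bis-silylated adduct 9 (not isolated), via C7-epimeric keto acid 10 (not isolated)
Conditions: CH2=CHMgBr (excess), CuBr·SMe2 (cat.), TMSCl, THF, −78 → −30 °C; then K2CO3, MeOH, 23 °C; acidify to pH 3
Reagents that add atoms: vinylmagnesium bromide, C=C[Mg]Br
Why: Copper-catalysed, TMSCl-accelerated conjugate addition should deliver vinyl axially, anti to the pseudoaxial C5 arm (which avoids A1,2 strain with the ring methyl) and on the face that keeps isopropyl equatorial, setting C10 trans to the arm; methanolic carbonate then removes the silyl groups and epimerises C7 to the all-equatorial ketone.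

Step 7
Reactants: 11 2-[(1S,2S,5R)-2-ethenyl-2-methyl-4-oxo-5-(propan-2-yl)cyclohexyl]acetic acid
Product: 12 2-[(1S,2S,4S,5R)-2-ethenyl-4-hydroxy-2-methyl-5-(propan-2-yl)cyclohexyl]acetic acid
Conditions: Li, NH3 (l), THF, t-BuOH, −78 → −33 °C; NH4Cl
Reagents that add atoms: none
Why: Dissolving-metal reduction is under thermodynamic control and should give the equatorial C8 alcohol (hydride reagents would be steered to the other face by the axial C10 methyl), while the carboxylate and the isolated vinyl group are inert.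

Step 8
Reactants: 12 2-[(1S,2S,4S,5R)-2-ethenyl-4-hydroxy-2-methyl-5-(propan-2-yl)cyclohexyl]acetic acid
Product: 13 1-[(1S,2S,4S,5R)-2-ethenyl-4-hydroxy-2-methyl-5-(propan-2-yl)cyclohexyl]propan-2-one
Conditions: MeLi (excess), THF, 0 → 23 °C; inverse quench into cold 1 M HCl
Reagents that add atoms: methyllithium, [Li]C
Why: Addition of methyllithium to the lithium carboxylate gives a stable geminal dialkoxide that releases the methyl ketone only on acidic quench (ketone synthesis from a carboxylic acid).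

Step 9
Reactants: 13 1-[(1S,2S,4S,5R)-2-ethenyl-4-hydroxy-2-methyl-5-(propan-2-yl)cyclohexyl]propan-2-one
Product: 14 3-[(1R,2S,4S,5R)-2-ethenyl-4-hydroxy-2-methyl-5-(propan-2-yl)cyclohexyl]but-3-en-2-one
Conditions: (CH2O)n, PhNHMe·CF3CO2H, THF, reflux
Reagents that add atoms: formaldehyde (as paraformaldehyde), C=O
Why: Mannich-type α-methylenation under acidic conditions should go through the more substituted enol (the C4 methylene side) of the methyl ketone, and loss of the amine gives the α-methylene ketone.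

Step 10
Reactants: 14 3-[(1R,2S,4S,5R)-2-ethenyl-4-hydroxy-2-methyl-5-(propan-2-yl)cyclohexyl]but-3-en-2-one
Product: 16 (1R,2R,4R,5S)-5-hydroxy-1-methyl-2-(3-oxobut-1-en-2-yl)-4-(propan-2-yl)cyclohexane-1-carbaldehyde, via vicinal diol 15 (not isolated)
Conditions: OsO4 (cat.), NaIO4, 2,6-lutidine, dioxane/H2O (3:1), 23 °C
Reagents that add atoms: osmium tetroxide, O=[Os](=O)(=O)=O (catalytic; oxygen replenished by sodium periodate, [Na+].[O-]I(=O)(=O)=O)
Why: Lemieux–Johnson cleavage, in which electrophilic OsO4 should dihydroxylate the isolated vinyl group far faster than the electron-poor enone alkene and periodate cleaves the diol to the C1 aldehyde.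

Step 11
Reactants: 16 (1R,2R,4R,5S)-5-hydroxy-1-methyl-2-(3-oxobut-1-en-2-yl)-4-(propan-2-yl)cyclohexane-1-carbaldehyde
Product: 18 1β,8α-bis(tert-butyldimethylsilyloxy)eudesm-4(15)-en-3-one, via bis-silyl dienol ether 17 (not isolated)
Conditions: TBSOTf (2.6 equiv), Et3N (2.4 equiv), CH2Cl2, −78 → 0 °C; aq. NaHCO3
Reagents that add atoms: tert-butyldimethylsilyl trifluoromethanesulfonate, CC(C)(C)[Si](C)(C)OS(=O)(=O)C(F)(F)F
Why: TBSOTf/Et3N first silylates the C8 hydroxyl and converts the methyl ketone into the 2-silyloxy-1,3-diene 17; the small excess of free silyl triflate then activates the aldehyde, the diene terminus C2 adds to C1, and the silyl group passes to the new C1 oxygen with regeneration of the triflate. The closest known reaction type is the intramolecular Mukaiyama aldol addition run as a one-flask silyl triflate/amine enolisation–aldol sequence. Ring A (C1–C2–C3–C4–C5–C10) is closed in a 6-(enolexo)-exo-trig mode, and the trans-diequatorial arms on C5 and C10 of ring B hold the two termini gauche, so the trans-decalin should form without strain. The new stereocentre C1 is controlled by the chair-like transition state, in which the bulky silylated oxygen should take the equatorial site (β, anti to the C10–C5 bond) and avoid the axial hydrogens on C5 and C9. The step needs regioselective enolisation, secured because C2 carries the only α-hydrogens (C4 is sp2 through the C15 methylene) and the aldehyde on quaternary C10 cannot enolise; it needs aldol rather than hetero-Diels–Alder closure, secured because that adduct would require a bridgehead double bond; and it needs no β-elimination, for which the low temperature and near-neutral medium are relied on.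

Step 12
Reactants: 18 1β,8α-bis(tert-butyldimethylsilyloxy)eudesm-4(15)-en-3-one
Product: 19 1β,8α-bis(tert-butyldimethylsilyloxy)eudesm-4(15)-en-3β-ol
Conditions: NaBH4, CeCl3·7H2O, MeOH/THF, −78 °C
Reagents that add atoms: none
Why: Luche reduction is 1,2-selective for the α-methylene ketone, and axial hydride delivery from the α-face of the trans-decalin should give the equatorial 3β-alcohol.

Step 13
Reactants: 19 1β,8α-bis(tert-butyldimethylsilyloxy)eudesm-4(15)-en-3β-ol; 20 (diphenoxyphosphoryl)acetic acid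
Product: 21 1β,8α-bis(tert-butyldimethylsilyloxy)eudesm-4(15)-en-3β-yl 2-(diphenoxyphosphoryl)acetate
Conditions: EDC·HCl, DMAP (cat.), CH2Cl2, 0 → 23 °C
Reagents that add atoms: none
Why: Steglich esterification of the only free hydroxyl, the C1 and C8 oxygens being blocked as silyl ethers.

Step 14
Reactants: 22 3,4-dihydroxybenzaldehyde
Product: 23 3,4-bis(tert-butyldimethylsilyloxy)benzaldehyde
Conditions: TBSCl, imidazole, DMF, 23 °C
Reagents that add atoms: tert-butyldimethylsilyl chloride, CC(C)(C)[Si](C)(C)Cl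
Why: Imidazole-promoted silylation of both phenols gives a catechol protection that comes off with the other silyl ethers at the end.

Step 15
Reactants: 21 1β,8α-bis(tert-butyldimethylsilyloxy)eudesm-4(15)-en-3β-yl 2-(diphenoxyphosphoryl)acetate; 23 3,4-bis(tert-butyldimethylsilyloxy)benzaldehyde
Product: 24 1β,8α-bis(tert-butyldimethylsilyloxy)eudesm-4(15)-en-3β-yl (2Z)-3-[3,4-bis(tert-butyldimethylsilyloxy)phenyl]prop-2-enoate
Conditions: NaH, THF, 0 °C; then 23, −78 → −20 °C
Reagents that add atoms: none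
Why: Horner–Wadsworth–Emmons olefination with a diaryl phosphonoacetate, whose fast and irreversible elimination from the kinetic adduct at low temperature should give the (Z)-cinnamate.

Step 16
Reactants: 24 1β,8α-bis(tert-butyldimethylsilyloxy)eudesm-4(15)-en-3β-yl (2Z)-3-[3,4-bis(tert-butyldimethylsilyloxy)phenyl]prop-2-enoate
Product: 25 (2S,4R,4aR,6S,7R,8aS)-4,6-dihydroxy-4a-methyl-1-methylidene-7-(propan-2-yl)decahydronaphthalen-2-yl (2Z)-3-(3,4-dihydroxyphenyl)prop-2-enoate (1β,8α-dihydroxyeudesm-4(15)-en-3β-yl (Z)-caffeate)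
Conditions: HF·pyridine, pyridine, THF, 0 → 23 °C, light excluded
Reagents that add atoms: none
Why: Fluoride cleavage of the two aryl and two secondary silyl ethers in a buffered, mildly acidic medium should avoid acyl migration to the C1 hydroxyl and Z-to-E isomerisation of the ester.

**Compound list**
1 | (R)-(−)-carvone | O=C1C(C)=CC[C@@H](C(C)=C)C1 | starting material
2 | (5R)-2-methyl-5-(propan-2-yl)cyclohex-2-en-1-one | O=C1C(C)=CC[C@@H](C(C)C)C1 | intermediate
3 | (1R,5R)-2-methyl-5-(propan-2-yl)cyclohex-2-en-1-ol | O[C@H]1C(C)=CC[C@@H](C(C)C)C1 | intermediate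
4 | (1S,5R)-2-methyl-5-(propan-2-yl)cyclohex-2-en-1-yl acetate | CC(=O)O[C@@H]1C(C)=CC[C@@H](C(C)C)C1 | intermediate
5 | 1-{[(1S,5R)-2-methyl-5-(propan-2-yl)cyclohex-2-en-1-yl]oxy}-1-(trimethylsilyloxy)ethene | C=C(O[Si](C)(C)C)O[C@@H]1C(C)=CC[C@@H](C(C)C)C1 | intermediate (not isolated)
6 | trimethylsilyl 2-[(1S,5S)-2-methyl-5-(propan-2-yl)cyclohex-2-en-1-yl]acetate | C[Si](C)(C)OC(=O)C[C@H]1C(C)=CC[C@H](C(C)C)C1 | intermediate (not isolated)
7 | 2-[(1S,5S)-2-methyl-5-(propan-2-yl)cyclohex-2-en-1-yl]acetic acid | OC(=O)C[C@H]1C(C)=CC[C@H](C(C)C)C1 | intermediate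
8 | 2-[(1S,5S)-2-methyl-4-oxo-5-(propan-2-yl)cyclohex-2-en-1-yl]acetic acid | OC(=O)C[C@H]1C(C)=CC(=O)[C@H](C(C)C)C1 | intermediate
9 | trimethylsilyl 2-[(1S,2S,5S)-2-ethenyl-2-methyl-5-(propan-2-yl)-4-(trimethylsilyloxy)cyclohex-3-en-1-yl]acetate | C=C[C@]1(C)C=C(O[Si](C)(C)C)[C@H](C(C)C)C[C@H]1CC(=O)O[Si](C)(C)C | intermediate (not isolated)
10 | 2-[(1S,2S,5S)-2-ethenyl-2-methyl-4-oxo-5-(propan-2-yl)cyclohexyl]acetic acid | C=C[C@]1(C)CC(=O)[C@H](C(C)C)C[C@H]1CC(=O)O | intermediate (not isolated)
11 | 2-[(1S,2S,5R)-2-ethenyl-2-methyl-4-oxo-5-(propan-2-yl)cyclohexyl]acetic acid | C=C[C@]1(C)CC(=O)[C@@H](C(C)C)C[C@H]1CC(=O)O | intermediate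
12 | 2-[(1S,2S,4S,5R)-2-ethenyl-4-hydroxy-2-methyl-5-(propan-2-yl)cyclohexyl]acetic acid | C=C[C@]1(C)C[C@H](O)[C@@H](C(C)C)C[C@H]1CC(=O)O | intermediate
13 | 1-[(1S,2S,4S,5R)-2-ethenyl-4-hydroxy-2-methyl-5-(propan-2-yl)cyclohexyl]propan-2-one | C=C[C@]1(C)C[C@H](O)[C@@H](C(C)C)C[C@H]1CC(C)=O | intermediate
14 | 3-[(1R,2S,4S,5R)-2-ethenyl-4-hydroxy-2-methyl-5-(propan-2-yl)cyclohexyl]but-3-en-2-one | C=C[C@]1(C)C[C@H](O)[C@@H](C(C)C)C[C@H]1C(=C)C(C)=O | intermediate
15 | 3-[(1R,2R,4S,5R)-2-(1,2-dihydroxyethyl)-4-hydroxy-2-methyl-5-(propan-2-yl)cyclohexyl]but-3-en-2-one (mixture at the new carbinol carbon) | OCC(O)[C@]1(C)C[C@H](O)[C@@H](C(C)C)C[C@H]1C(=C)C(C)=O | intermediate (not isolated)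
16 | (1R,2R,4R,5S)-5-hydroxy-1-methyl-2-(3-oxobut-1-en-2-yl)-4-(propan-2-yl)cyclohexane-1-carbaldehyde | O=C[C@]1(C)C[C@H](O)[C@@H](C(C)C)C[C@H]1C(=C)C(C)=O | intermediate
17 | (1R,2S,4R,5S)-5-(tert-butyldimethylsilyloxy)-2-[3-(tert-butyldimethylsilyloxy)buta-1,3-dien-2-yl]-1-methyl-4-(propan-2-yl)cyclohexane-1-carbaldehyde | O=C[C@]1(C)C[C@H](O[Si](C)(C)C(C)(C)C)[C@@H](C(C)C)C[C@H]1C(=C)C(=C)O[Si](C)(C)C(C)(C)C | intermediate (not isolated)
18 | 1β,8α-bis(tert-butyldimethylsilyloxy)eudesm-4(15)-en-3-one | C=C1C(=O)C[C@@H](O[Si](C)(C)C(C)(C)C)[C@]2(C)C[C@H](O[Si](C)(C)C(C)(C)C)[C@@H](C(C)C)C[C@@H]12 | intermediate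
19 | 1β,8α-bis(tert-butyldimethylsilyloxy)eudesm-4(15)-en-3β-ol | C=C1[C@@H](O)C[C@@H](O[Si](C)(C)C(C)(C)C)[C@]2(C)C[C@H](O[Si](C)(C)C(C)(C)C)[C@@H](C(C)C)C[C@@H]12 | intermediate
20 | (diphenoxyphosphoryl)acetic acid | OC(=O)CP(=O)(Oc1ccccc1)Oc1ccccc1 | starting material
21 | 1β,8α-bis(tert-butyldimethylsilyloxy)eudesm-4(15)-en-3β-yl 2-(diphenoxyphosphoryl)acetate | C=C1[C@@H](OC(=O)CP(=O)(Oc2ccccc2)Oc2ccccc2)C[C@@H](O[Si](C)(C)C(C)(C)C)[C@]3(C)C[C@H](O[Si](C)(C)C(C)(C)C)[C@@H](C(C)C)C[C@@H]13 | intermediate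
22 | 3,4-dihydroxybenzaldehyde | O=Cc1ccc(O)c(O)c1 | starting material
23 | 3,4-bis(tert-butyldimethylsilyloxy)benzaldehyde | O=Cc1ccc(O[Si](C)(C)C(C)(C)C)c(O[Si](C)(C)C(C)(C)C)c1 | intermediate
24 | 1β,8α-bis(tert-butyldimethylsilyloxy)eudesm-4(15)-en-3β-yl (2Z)-3-[3,4-bis(tert-butyldimethylsilyloxy)phenyl]prop-2-enoate | C=C1[C@@H](OC(=O)/C=C\c2ccc(O[Si](C)(C)C(C)(C)C)c(O[Si](C)(C)C(C)(C)C)c2)C[C@@H](O[Si](C)(C)C(C)(C)C)[C@]3(C)C[C@H](O[Si](C)(C)C(C)(C)C)[C@@H](C(C)C)C[C@@H]13 | intermediate
25 | (2S,4R,4aR,6S,7R,8aS)-4,6-dihydroxy-4a-methyl-1-methylidene-7-(propan-2-yl)decahydronaphthalen-2-yl (2Z)-3-(3,4-dihydroxyphenyl)prop-2-enoate | C=C1[C@@H](OC(=O)/C=C\c2ccc(O)c(O)c2)C[C@@H](O)[C@]2(C)C[C@H](O)[C@@H](C(C)C)C[C@@H]12 | target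

Total step count: 16. Longest linear sequence: 15 steps (steps 1–13, 15 and 16, from 1).

**Steps most likely to fail**

Step 11 (key step). The aldehyde may be attacked on the wrong face, giving the C1 epimer, or the β-silyloxy ketone may eliminate to the cross-conjugated dienone. The fallback sets out from 16 and comes back at 18. Compound 16 would be cyclised under reversible, thermodynamic conditions (KOt-Bu, catalytic, t-BuOH/THF, 0 °C), where retro-aldol equilibration should funnel the material to the equatorial alcohol 1β,8α-dihydroxyeudesm-4(15)-en-3-one F1. Silylation of both hydroxyls of F1 (TBSOTf, 2,6-lutidine, CH2Cl2, −78 °C) then gives 18.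

Step 9. The Mannich reaction may take place on the methyl side of the ketone or run on to bis-adducts and oligomers of the enone. The fallback sets out from 12 and comes back at 14; it puts the methylene on while only one α-position exists. The trianion of 12 (LiN(i-Pr)2, 3.3 equiv, THF, −78 → 0 °C) is aminomethylated with N,N-dimethylmethyleneiminium iodide to the amino acid 3-(dimethylamino)-2-[(1S,2S,4S,5R)-2-ethenyl-4-hydroxy-2-methyl-5-(propan-2-yl)cyclohexyl]propanoic acid F2. N-Methylation (MeI) and elimination (NaHCO3) give the α-methylene acid 2-[(1R,2S,4S,5R)-2-ethenyl-4-hydroxy-2-methyl-5-(propan-2-yl)cyclohexyl]prop-2-enoic acid F3. Coupling with MeNHOMe·HCl (EDC, N-methylmorpholine, CH2Cl2) gives the N-methoxy-N-methylamide F4, and MeMgBr (THF, 0 °C) converts F4 into 14.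

Step 6. Carbonyl addition or enolisation may outrun conjugate addition at the hindered β-carbon in the presence of the carboxylate, or the nucleophile may enter on the wrong face. The fallback sets out from 8 and comes back at 11. Hosomi–Sakurai allylation of 8 (allyltrimethylsilane, TiCl4, CH2Cl2, −78 °C), followed by K2CO3/MeOH, gives the allyl keto acid 2-[(1S,2R,5R)-2-methyl-4-oxo-5-(propan-2-yl)-2-(prop-2-en-1-yl)cyclohexyl]acetic acid F5, with allyl trans to the acetic acid arm by the same stereoelectronic argument. Alkene migration with RuHCl(CO)(PPh3)3 (toluene, 80 °C) gives the (E)-propenyl keto acid F6. Ethenolysis (second-generation Grubbs catalyst, ethylene, CH2Cl2) shortens F6 to the vinyl compound 11.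

**Further compounds**
F1 | step 11 | 1β,8α-dihydroxyeudesm-4(15)-en-3-one | C=C1C(=O)C[C@@H](O)[C@]2(C)C[C@H](O)[C@@H](C(C)C)C[C@@H]12
F2 | step 9 | 3-(dimethylamino)-2-[(1S,2S,4S,5R)-2-ethenyl-4-hydroxy-2-methyl-5-(propan-2-yl)cyclohexyl]propanoic acid (mixture at the α-carbon) | C=C[C@]1(C)C[C@H](O)[C@@H](C(C)C)C[C@H]1C(CN(C)C)C(=O)O
F3 | step 9 | 2-[(1R,2S,4S,5R)-2-ethenyl-4-hydroxy-2-methyl-5-(propan-2-yl)cyclohexyl]prop-2-enoic acid | C=C[C@]1(C)C[C@H](O)[C@@H](C(C)C)C[C@H]1C(=C)C(=O)O
F4 | step 9 | 2-[(1R,2S,4S,5R)-2-ethenyl-4-hydroxy-2-methyl-5-(propan-2-yl)cyclohexyl]-N-methoxy-N-methylprop-2-enamide | C=C[C@]1(C)C[C@H](O)[C@@H](C(C)C)C[C@H]1C(=C)C(=O)N(C)OC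
F5 | step 6 | 2-[(1S,2R,5R)-2-methyl-4-oxo-5-(propan-2-yl)-2-(prop-2-en-1-yl)cyclohexyl]acetic acid | C=CC[C@]1(C)CC(=O)[C@@H](C(C)C)C[C@H]1CC(=O)O
F6 | step 6 | 2-[(1S,2R,5R)-2-methyl-4-oxo-5-(propan-2-yl)-2-[(1E)-prop-1-en-1-yl]cyclohexyl]acetic acid | C/C=C/[C@]1(C)CC(=O)[C@@H](C(C)C)C[C@H]1CC(=O)O
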